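The six-membered dienone ring is assembled from a four-membered one. Its atoms C4(OMe)(alkenyl)–C5(OMe)=C6H–C1(=O) carry the oxygen pattern of a semisquarate-derived cyclobutenone, and C2(propenyl)=C3H is the triple bond of (E)-pent-3-en-1-yne. In the key step zerovalent nickel inserts this enyne into the acyl–C4 bond of (S)-4-alkenyl-3,4-dimethoxycyclobut-2-enone. This two-carbon ring expansion closes the cyclohexa-2,5-dienone, places the propenyl group on C2 and carries the quaternary C4 stereocentre over with retention, giving the target directly. The precursor comes from methyl semisquarate and a stereodefined alkenyllithium in one operation and is resolved by chromatography on a chiral phase before the expansion.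

Key step: step 7

Assumption: dienone atoms are numbered C1 (carbonyl), C2 (propenyl-bearing), C3, C4 (quaternary, S), C5 (methoxy-bearing), C6. The two fractions of the resolution in step 5 are to be assigned (vibrational circular dichroism) before use.

Step 1
Reactants: 1 4-iodo-1,2-dimethoxybenzene; 2 propyne
Product: 3 1,2-dimethoxy-4-(prop-1-yn-1-yl)benzene
Conditions: PdCl2(PPh3)2 (2 mol %), CuI (4 mol %), Et3N, THF, rt
Reagents that add atoms: none
Why: Sonogashira coupling of an aryl iodide with a terminal alkyne is routine and creates no stereocentre.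

Step 2
Reactants: 3 1,2-dimethoxy-4-(prop-1-yn-1-yl)benzene
Product: 5 (E)-4-(2-iodoprop-1-en-1-yl)-1,2-dimethoxybenzene, via alkenylzirconocene chloride 4 (not isolated)
Conditions: Cp2Zr(H)Cl (1.5 equiv), THF, rt → 50 °C; then I2, 0 °C
Reagents that add atoms: iodine, II
Why: syn-hydrozirconation should place zirconium on the methyl-bearing, less hindered alkyne carbon after equilibration with excess hydride, and iodinolysis with retention should give the iodide in which aryl and methyl are cis.

Step 3
Reactants: 6 dimethyl squarate (3,4-dimethoxycyclobut-3-ene-1,2-dione)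
Product: 8 3-methoxycyclobut-3-ene-1,2-dione (methyl semisquarate), via hydroxycyclobutenone 7 (not isolated)
Conditions: LiAlH(OtBu)3, THF, −78 → 0 °C, 1 M HCl work-up; then conc. HCl (cat.), CH2Cl2, rt
Reagents that add atoms: water, O
Why: bulky-hydride 1,2-reduction of one squarate carbonyl, then acid-induced ionisation of the allylic hydroxyl, capture of the oxocarbenium ion by water and loss of methanol (a 1,3-carbonyl transposition known for squarate diesters) should give the semisquarate.

Step 4
Reactants: 5 (E)-4-(2-iodoprop-1-en-1-yl)-1,2-dimethoxybenzene; 8 3-methoxycyclobut-3-ene-1,2-dione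
Product: 11 rac-4-[(E)-1-(3,4-dimethoxyphenyl)prop-1-en-2-yl]-3,4-dimethoxycyclobut-2-en-1-one, via alkenyllithium 9 (not isolated), via lithium alkoxide 10 (not isolated)
Conditions: 5, t-BuLi (2 equiv), Et2O, −78 °C; then 8, THF, −78 °C; then MeOTf (3 equiv), −78 → −20 °C
Reagents that add atoms: methyl trifluoromethanesulfonate, COS(=O)(=O)C(F)(F)F
Why: iodine–lithium exchange with retention of alkene geometry, 1,2-addition to the ketone carbonyl next to the methoxy-bearing carbon (not the deactivated vinylogous ester carbonyl) and O-methylation of the alkoxide in the flask should give the quaternary ether, whose stereocentre forms as the racemate.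

Step 5
Reactants: 11 rac-4-[(E)-1-(3,4-dimethoxyphenyl)prop-1-en-2-yl]-3,4-dimethoxycyclobut-2-en-1-one
Product: 12 (S)-4-[(E)-1-(3,4-dimethoxyphenyl)prop-1-en-2-yl]-3,4-dimethoxycyclobut-2-en-1-one
Conditions: preparative SFC, amylose tris(3,5-dimethylphenylcarbamate) phase, CO2/iPrOH, rt
Reagents that add atoms: none
Why: resolution of enantiomers on a chiral stationary phase; no bond is made, the quaternary ether cannot epimerise at room temperature, and the (S) fraction fixes the absolute configuration that step 7 carries into the target.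

Step 6
Reactants: 13 (E)-but-2-enal (crotonaldehyde)
Product: 14 (E)-pent-3-en-1-yne
Conditions: TMSCHN2, LiN(iPr)2, THF, −78 °C; then 13, −78 °C → rt; acid wash, distilled and used as a titrated THF solution
Reagents that add atoms: (trimethylsilyl)diazomethane, C[Si](C)(C)C=[N+]=[N-]
Why: Colvin rearrangement (1,2-addition of the lithiated diazo reagent, loss of silanolate and nitrogen, 1,2-hydrogen shift of the alkylidene carbene) should turn the aldehyde into the terminal alkyne without touching the (E)-alkene.

Step 7
Reactants: 12 (S)-4-[(E)-1-(3,4-dimethoxyphenyl)prop-1-en-2-yl]-3,4-dimethoxycyclobut-2-en-1-one; 14 (E)-pent-3-en-1-yne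
Product: 15 (S)-4-[(E)-1-(3,4-dimethoxyphenyl)prop-1-en-2-yl]-4,5-dimethoxy-2-[(E)-prop-1-en-1-yl]cyclohexa-2,5-dien-1-one
Conditions: Ni(cod)2 (10 mol %), PPh3 (20 mol %), 14 (3 equiv), THF/toluene, 0 °C → rt
Reagents that add atoms: none
Why: Proposed new method: zerovalent nickel should insert oxidatively into the strained acyl–C4 σ bond of 12 (the bond that also breaks in thermal cyclobutenone ring opening) to give a nickelacyclopentenone, the enyne should then insert into the Ni–C4 bond, and C(acyl)–C(sp2) reductive elimination should release the dienone and the catalyst. The closest known reaction type is the nickel-catalysed annulation of cyclobutenones with alkynes to phenols; here C4 is fully substituted, so the first-formed cyclohexa-2,5-dienone cannot tautomerise and is the product. The six-membered ring is closed by reductive elimination from a seven-membered nickelacycle, a formal [4+2] ring expansion by two atoms in which C1 and C4–C6 come from the four-membered ring and C2–C3 from the alkyne. No stereocentre is created: C4 is carried over, and retention is expected because oxidative addition and migratory insertion both proceed with retention at carbon and the metal stays on the face it entered. The step needs regioselectivity (the unsubstituted alkyne terminus must bond to C4), which the bulk of the quaternary C4 and the preference of nickel for the alkenyl-substituted, allyl-stabilised alkyne carbon both support. It also needs chemoselectivity over closure onto the styrenyl side chain and over alkyne oligomerisation, which the low temperature (far below the thermal ring-opening temperature of 12) and the excess of enyne are meant to secure.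

Compound list
1 | 4-iodo-1,2-dimethoxybenzene | COc1ccc(I)cc1OC | starting material
2 | propyne | CC#C | starting material
3 | 1,2-dimethoxy-4-(prop-1-yn-1-yl)benzene | CC#Cc1ccc(OC)c(OC)c1 | intermediate
4 | (E)-chlorobis(cyclopentadienyl)[1-(3,4-dimethoxyphenyl)prop-1-en-2-yl]zirconium (zirconium trans to aryl) | Cl[Zr](C1C=CC=C1)(C1C=CC=C1)/C(C)=C/c1ccc(OC)c(OC)c1 | intermediate
5 | (E)-4-(2-iodoprop-1-en-1-yl)-1,2-dimethoxybenzene (iodine trans to aryl) | I/C(C)=C/c1ccc(OC)c(OC)c1 | intermediate
6 | dimethyl squarate (3,4-dimethoxycyclobut-3-ene-1,2-dione) | COC1=C(OC)C(=O)C1=O | starting material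
7 | rac-4-hydroxy-2,3-dimethoxycyclobut-2-en-1-one | COC1=C(OC)C(O)C1=O | intermediate
8 | 3-methoxycyclobut-3-ene-1,2-dione (methyl semisquarate) | COC1=CC(=O)C1=O | intermediate
9 | (Z)-[1-(3,4-dimethoxyphenyl)prop-1-en-2-yl]lithium (lithium trans to aryl) | [Li]/C(C)=C/c1ccc(OC)c(OC)c1 | intermediate
10 | rac-lithium 1-[(E)-1-(3,4-dimethoxyphenyl)prop-1-en-2-yl]-2-methoxy-4-oxocyclobut-2-en-1-olate | [Li]OC1(/C(C)=C/c2ccc(OC)c(OC)c2)C(OC)=CC1=O | intermediate
11 | rac-4-[(E)-1-(3,4-dimethoxyphenyl)prop-1-en-2-yl]-3,4-dimethoxycyclobut-2-en-1-one | COC1=CC(=O)C1(OC)/C(C)=C/c1ccc(OC)c(OC)c1 | intermediate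
12 | (S)-4-[(E)-1-(3,4-dimethoxyphenyl)prop-1-en-2-yl]-3,4-dimethoxycyclobut-2-en-1-one | O=C1[C@](OC)(/C(C)=C/c2ccc(OC)c(OC)c2)C(OC)=C1 | intermediate
13 | (E)-but-2-enal | C/C=C/C=O | starting material
14 | (E)-pent-3-en-1-yne | C/C=C/C#C | intermediate
15 | (S)-4-[(E)-1-(3,4-dimethoxyphenyl)prop-1-en-2-yl]-4,5-dimethoxy-2-[(E)-prop-1-en-1-yl]cyclohexa-2,5-dien-1-one | C/C=C/C1=C[C@](OC)(/C(C)=C/c2ccc(OC)c(OC)c2)C(OC)=CC1=O | target

Total step count: 7. Longest linear sequence: 5 steps (steps 1, 2, 4, 5, 7).

Steps most likely to fail

Step 7 (Proposed new method). The nickel intermediate may collapse onto the styrenyl side chain before the enyne inserts. The alkyne may also insert the wrong way round or oligomerise, and configuration at C4 may erode if the metal-bound vinylketene isomerises.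

The fallback uses the thermal, known four-to-six ring expansion of a 4-alkynylcyclobutenone and sets out from 8, with 5 as the second building block. An alkyl-substituted alkyne is used because a conjugating substituent would steer that rearrangement towards a five-membered ring.
- The lithium acetylide of pent-1-en-4-yne (n-BuLi, THF, −78 °C) should add to 8 to give rac-4-hydroxy-3-methoxy-4-(pent-4-en-1-yn-1-yl)cyclobut-2-en-1-one F1.
- Moore rearrangement (p-xylene, reflux) should expand F1 to 2-methoxy-5-(prop-2-en-1-yl)cyclohexa-2,5-diene-1,4-dione F2.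
- Alkenyllithium 9 (made from 5 as in step 4) should add at −78 °C to the carbonyl next to the methoxy-bearing carbon, which is the more electrophilic and less hindered one. This should give rac-4-[(E)-1-(3,4-dimethoxyphenyl)prop-1-en-2-yl]-4-hydroxy-5-methoxy-2-(prop-2-en-1-yl)cyclohexa-2,5-dien-1-one F3.
- MeI/Ag2O in MeCN should give the methyl ether rac-4-[(E)-1-(3,4-dimethoxyphenyl)prop-1-en-2-yl]-4,5-dimethoxy-2-(prop-2-en-1-yl)cyclohexa-2,5-dien-1-one F4.
- RuHCl(CO)(PPh3)3 (cat., toluene, 80 °C) should move the allyl double bond into conjugation to give rac-4-[(E)-1-(3,4-dimethoxyphenyl)prop-1-en-2-yl]-4,5-dimethoxy-2-[(E)-prop-1-en-1-yl]cyclohexa-2,5-dien-1-one F5.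
- Preparative SFC on the chiral phase of step 5 comes back to the route at 15.

Step 4. Methylation of the hindered tertiary lithium alkoxide may be incomplete, or the alkoxide may open anionically on warming before it is trapped.

The fallback sets out from 5 and 8. The addition is quenched at −78 °C with aqueous NH4Cl and rac-4-[(E)-1-(3,4-dimethoxyphenyl)prop-1-en-2-yl]-4-hydroxy-3-methoxycyclobut-2-en-1-one F6 is isolated. It is then methylated under neutral conditions (MeI, Ag2O, MeCN, rt), which comes back to the route at 11.

Step 2. Regiocontrol in the hydrozirconation may be incomplete, with some metal ending on the aryl-bearing carbon and giving the isomeric iodide.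

The fallback sets out from 3. Copper-catalysed syn-hydroboration (CuCl, Xantphos, NaOtBu, B2pin2, MeOH, THF, rt) places boron on the carbon remote from the aryl group and should give (Z)-2-[1-(3,4-dimethoxyphenyl)prop-1-en-2-yl]-4,4,5,5-tetramethyl-1,3,2-dioxaborolane F7. Iododeboronation with retention (I2, NaOH, THF/H2O, 0 °C) comes back to the route at 5.

Further compounds
F1 | step 7 | rac-4-hydroxy-3-methoxy-4-(pent-4-en-1-yn-1-yl)cyclobut-2-en-1-one | COC1=CC(=O)C1(O)C#CCC=C
F2 | step 7 | 2-methoxy-5-(prop-2-en-1-yl)cyclohexa-2,5-diene-1,4-dione | COC1=CC(=O)C(CC=C)=CC1=O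
F3 | step 7 | rac-4-[(E)-1-(3,4-dimethoxyphenyl)prop-1-en-2-yl]-4-hydroxy-5-methoxy-2-(prop-2-en-1-yl)cyclohexa-2,5-dien-1-one | C=CCC1=CC(O)(/C(C)=C/c2ccc(OC)c(OC)c2)C(OC)=CC1=O
F4 | step 7 | rac-4-[(E)-1-(3,4-dimethoxyphenyl)prop-1-en-2-yl]-4,5-dimethoxy-2-(prop-2-en-1-yl)cyclohexa-2,5-dien-1-one | C=CCC1=CC(OC)(/C(C)=C/c2ccc(OC)c(OC)c2)C(OC)=CC1=O
F5 | step 7 | rac-4-[(E)-1-(3,4-dimethoxyphenyl)prop-1-en-2-yl]-4,5-dimethoxy-2-[(E)-prop-1-en-1-yl]cyclohexa-2,5-dien-1-one | C/C=C/C1=CC(OC)(/C(C)=C/c2ccc(OC)c(OC)c2)C(OC)=CC1=O
F6 | step 4 | rac-4-[(E)-1-(3,4-dimethoxyphenyl)prop-1-en-2-yl]-4-hydroxy-3-methoxycyclobut-2-en-1-one | COC1=CC(=O)C1(O)/C(C)=C/c1ccc(OC)c(OC)c1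
F7 | step 2 | (Z)-2-[1-(3,4-dimethoxyphenyl)prop-1-en-2-yl]-4,4,5,5-tetramethyl-1,3,2-dioxaborolane | CC1(C)OB(OC1(C)C)/C(C)=C/c1ccc(OC)c(OC)c1
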